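**Early times.** Early in a flask the mono adduct is new and free to meet the coupling partner. Later part of it sits as isomer of the product, and no step on the list lets the partner attack that isomer. The readings do not time this exchange: the ochre fall in mono, from 23.3% at 2.50 min to 13.0% at 6.00 min, may be attack by the partner.

| setting | grey | blue | ochre | dawn | autumn | spring | midnight |
|---|---|---|---|---|---|---|---|
| substrate | 0.40 M | 0.40 M | 0.40 M | 0.40 M (fed, over 10 min) | 0.40 M (fed, over 10 min) | 0.40 M | 0.40 M |
| coupling partner | 1 equiv | 1.4 equiv | 2.2 equiv | 1.00 equiv | 1.00 equiv | 1.00 equiv | 1.00 equiv (fed, over 2.5 min) |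
| temperature | −25 °C | −14 °C | −25 °C | −20 °C |  | −20 °C | −20 °C |
| remark | run made earlier | run made earlier | run made earlier | all else is in the flask from the start; the feed brings no volume worth counting | the addition at −60 °C, then warmed to −20 °C; the feed brings no volume worth counting | everything together at the start | all else is in the flask from the start; the feed brings no volume worth counting |
| time |  |  |  | 50 min | 50 min | 50 min | 50 min |

- grey (time / min: mono adduct / %, bis adduct / %, substrate / %): 8.00: 29.6, 16.8, 21.7; 15.0: 27.7, 15.5, 19.5; 25.0: 31.0, 14.0, 20.8; 30.0: 29.4, 16.3, 21.2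
- blue (time / min: mono adduct / %, bis adduct / %, substrate / %): 4.00: 41.9, 32.2, 7.4; 10.0: 41.4, 31.8, 8.6; 20.0: 41.1, 31.4, 7.5; 30.0: 43.0, 32.8, 8.8
- ochre (time / min: mono adduct / %, bis adduct / %, substrate / %): 2.50: 23.3, 36.7, 0.4; 6.00: 13.0, 35.4, 0; 12.0: 15.2, 36.4, 0; 30.0: 15.3, 32.7, 0.8

(standard deviation of a reading: 1 percentage point)

- steps under discussion: substrate + coupling partner -> mono adduct; coupling partner + mono adduct -> bis adduct; coupling partner + bis adduct -> tris adduct; coupling partner + tris adduct -> tetra adduct; mono adduct <-> isomer of the product

1. the flask that comes out highest in share of mono adduct in mono adduct plus bis adduct, or "all alike" when all lie within 1.5 percentage points (dawn / autumn / spring / midnight / all alike)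
2. share of mono adduct in mono adduct plus bis adduct at the end, dawn
3. share of mono adduct in mono adduct plus bis adduct at the end, autumn
4. share of mono adduct in mono adduct plus bis adduct at the end, spring
5. share of mono adduct in mono adduct plus bis adduct at the end, midnight

**Unseen species.** The grey readings stay flat, so I average them: substrate 20.8%, mono 29.4%, bis 15.7%. I assume the partner, the limiting reagent, is used up, and I neglect tetra adduct. The substrate and partner balances then give tris 2.57% and isomer 31.6%. The same balances on the blue averages, mono 41.8%, bis 32.0% and substrate 8.07%, give tris 8.01% and isomer 10.0%.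

**Isomer ratio.** The ratio [isomer of the product]/[mono adduct], an equilibrium constant, reads 1.07 in grey and 0.239 in blue. A van 't Hoff line through both gives a heat release of 72.9 kJ mol⁻¹, so the isomer ratio at −20 °C is 0.534.

**First round.** I keep grey's bis and tris. The partner balance then leaves mono plus isomer at 61.0%, and the ratio splits this into a mono share of 71.8%.

**Weak link.** Unchanged bis is the weak assumption: the ratio at −20 °C is lower than in grey, and I expect that to expose more mono. I take exposure as the midpoint between wholly free and the settled free fraction: 0.741 in grey, 0.826 at −20 °C. Scaling bis by these gives 17.4%, mono plus isomer 57.4%, and a share of 68.2%. I commit to this for spring, carry it to autumn and midnight, and leave dawn open, where substrate enters the whole partner charge.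

**The result.** The forecast, saying “Dawn has partner in excess, so over-addition gives an ochre-like share”, puts midnight highest, with dawn 33%, autumn 68%, spring 70%, midnight 73%. The flasks give dawn 53.7%, autumn 69.1%, spring 69.1%, midnight 70.8%, so midnight is highest.

    substrate + coupling partner → mono adduct (k = 0.130 M⁻¹ s⁻¹, Ea = 54.0 kJ mol⁻¹)
    coupling partner + mono adduct → bis adduct (k = 0.0480 M⁻¹ s⁻¹, Ea = 57.0 kJ mol⁻¹)
    coupling partner + bis adduct → tris adduct (k = 0.0260 M⁻¹ s⁻¹, Ea = 45.0 kJ mol⁻¹)
    coupling partner + tris adduct → tetra adduct (k = 0.0420 M⁻¹ s⁻¹, Ea = 55.0 kJ mol⁻¹)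
    mono adduct ⇌ isomer of the product (K = 0.550, k = 0.00760 s⁻¹, Ea = 61.0 kJ mol⁻¹, ΔH = −75.0 kJ mol⁻¹)
    (constants at −20 °C)

**Warmer neighbour.** Spring ends at isomer over mono 0.550, beside my 0.534. A repeat of midnight at −5 °C takes the same reckoning: the line carries 0.534 to a ratio of 0.0768, exposure 0.964, bis 20.4%, mono plus isomer 51.6%, and a share of 70.2%. That flask ends with bis 19.5%, isomer 3.87% and a share of 72.6%.

(All runs stem from a simulated flask for an exercise; the scatter is artificial.)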